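The cyclohexene ring (C5–C10) of the target, with its tetrasubstituted C5=C10 alkene carrying the C4 side chain, is read as a hydrogenated 1-(alk-1-en-2-yl)cyclohexene: dehydrogenation across C4–C15 gives the diene that exo ring-closing enyne metathesis delivers. One ruthenium-catalysed step thus joins a C5≡C4 alkyne to a C10 methallyl alkene, closing the carbocycle and forming both the C5=C10 and C4=C15 bonds. Its precursor is a cis-4,5-disubstituted γ-butyrolactone (C7, C8, C11, C12) that carries the methallyl group at C8 and, at C7, a silyl-protected propargylic carbinol (C6) with the alkyne and the C1–C3 chain; aldol and allylboration set C6–C8 beforehand, and hydrogenation sets C4 afterwards.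

Key step: step 10

Remark: carbon labels are C1 (side-chain CH2O), C4 (side-chain CH), C15 (its methyl), C5=C10 (ring alkene), C14 (ring methyl), C6 (ester-bearing CH), C7/C8 (ring fusion), C9 (ring CH2), C11/C12/C13 (lactone α-carbon, carbonyl, methylidene); 2-methylallylmagnesium chloride is taken as the commercial THF solution, and (+)-Ipc2BOMe means the methoxyborane derived from (−)-α-pinene.

Step 1
Reactants: 1 pent-4-yn-1-ol
Product: 2 1-methoxy-4-[(pent-4-yn-1-yloxy)methyl]benzene
Conditions: NaH, PMBCl, Bu4NI (cat.), DMF, 0 °C → rt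
Reagents that add atoms: 4-methoxybenzyl chloride (PMBCl), COc1ccc(CCl)cc1
Why: Williamson ether synthesis in which the alkoxide forms long before the acetylenic C–H is touched, giving a C1 ether that can be removed oxidatively at the end without affecting esters or silyl ethers.

Step 2
Reactants: 2 PMB ether of pent-4-yn-1-ol
Product: 4 6-[(4-methoxybenzyl)oxy]hex-2-ynal, via lithium acetylide 3 (not isolated)
Conditions: n-BuLi, THF, −78 °C; DMF, −78 → 0 °C; inverse quench into aq KH2PO4
Reagents that add atoms: N,N-dimethylformamide, CN(C)C=O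
Why: Formylation of a lithium acetylide with DMF, the aminoalkoxide adduct being hydrolysed only in the buffered inverse quench so that dimethylamine does not add to the ynal.

Step 3
Reactants: 5 mono-tert-butyl succinate; 6 (4S)-4-benzyl-1,3-oxazolidin-2-one
Product: 8 tert-butyl 4-[(4S)-4-benzyl-2-oxo-1,3-oxazolidin-3-yl]-4-oxobutanoate, via mixed pivalic anhydride 7 (not isolated)
Conditions: PivCl, Et3N, THF, −20 °C; then LiCl, 6, −20 °C → rt
Reagents that add atoms: none
Why: N-acylation of an oxazolidinone through a mixed anhydride, the nitrogen attacking the unhindered succinyl carbonyl and not the pivaloyl one.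

Step 4
Reactants: 8 succinate imide; 4 ynal
Product: 10 tert-butyl (3S,4S)-3-{[(4S)-4-benzyl-2-oxo-1,3-oxazolidin-3-yl]carbonyl}-4-hydroxy-9-[(4-methoxybenzyl)oxy]non-5-ynoate, via Z-boron enolate 9 (not isolated)
Conditions: n-Bu2BOTf, i-Pr2NEt, CH2Cl2, 0 °C; 4, −78 → 0 °C; pH 7 buffer, MeOH, H2O2, 0 °C
Reagents that add atoms: none
Why: Evans syn aldol reaction in which the imide (not the ester) is enolized to the Z-boron enolate and the chair Zimmerman–Traxler transition state, with the benzyl group turned away, sets C7 and C6 together as the syn pair that later places the C6 oxygen trans to the lactone ring.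

Step 5
Reactants: 10 aldol adduct
Product: 11 tert-butyl (3S,4S)-3-{[(4S)-4-benzyl-2-oxo-1,3-oxazolidin-3-yl]carbonyl}-4-[(tert-butyldimethylsilyl)oxy]-9-[(4-methoxybenzyl)oxy]non-5-ynoate
Conditions: TBSOTf, 2,6-lutidine, CH2Cl2, −78 → 0 °C
Reagents that add atoms: tert-butyldimethylsilyl trifluoromethanesulfonate, CC(C)(C)[Si](C)(C)OS(=O)(=O)C(F)(F)F
Why: Silylation of a secondary alcohol with a silyl triflate and a hindered base, mild enough to avoid retro-aldol cleavage and needed so that later only the C8 oxygen can lactonize onto C12.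

Step 6
Reactants: 11 silylated aldol adduct
Product: 12 tert-butyl (3R,4S)-4-[(tert-butyldimethylsilyl)oxy]-3-(hydroxymethyl)-9-[(4-methoxybenzyl)oxy]non-5-ynoate
Conditions: LiBH4, MeOH (1 equiv), THF, 0 °C
Reagents that add atoms: none
Why: Reductive removal of the oxazolidinone auxiliary with LiBH4, which attacks the activated imide carbonyl and spares the hindered tert-butyl ester, C7 keeping its configuration (its descriptor changes only through CIP priorities).

Step 7
Reactants: 12 primary alcohol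
Product: 13 tert-butyl (3S,4S)-4-[(tert-butyldimethylsilyl)oxy]-3-formyl-9-[(4-methoxybenzyl)oxy]non-5-ynoate
Conditions: Dess–Martin periodinane, CH2Cl2, 0 °C → rt
Reagents that add atoms: none
Why: Dess–Martin oxidation under near-neutral conditions, so that the α-branched β-silyloxy aldehyde neither epimerizes at C7 nor eliminates silanol before it is used at once.

Step 8
Reactants: 13 aldehyde; 14 2-methylallylmagnesium chloride
Product: 16 tert-butyl (3R,4S)-4-[(tert-butyldimethylsilyl)oxy]-3-[(1R)-1-hydroxy-3-methylbut-3-en-1-yl]-9-[(4-methoxybenzyl)oxy]non-5-ynoate, via B-methallyldiisopinocampheylborane 15 (not isolated)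
Conditions: (+)-Ipc2BOMe, 14, Et2O, 0 °C → rt, MgCl(OMe) filtered off; 13, −78 °C; then NaOH, H2O2, 0 °C → rt
Reagents that add atoms: none
Why: Brown methallylation through a closed chair transition state, in which the borane carrying the isopinocampheyl groups from (−)-α-pinene adds to the Re face of the aldehyde and so sets C8 as R (C8–O anti to the C7 branch and 1,3-anti to the C6 oxygen) by reagent control over the weak Felkin bias of the α-centre.

Step 9
Reactants: 16 hydroxy tert-butyl ester
Product: 17 (4R,5R)-4-{(1S)-1-[(tert-butyldimethylsilyl)oxy]-6-[(4-methoxybenzyl)oxy]hex-2-yn-1-yl}-5-(2-methylprop-2-en-1-yl)oxolan-2-one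
Conditions: p-TsOH·H2O (0.1 equiv), CH2Cl2, rt
Reagents that add atoms: none
Why: Acid-catalysed lactonization (intramolecular transesterification) of a γ-hydroxy tert-butyl ester with loss of tert-butanol, in which only the C8 hydroxyl is free, C7 and C8 are untouched and the cis-4,5-disubstituted lactone results, while the TBS and PMB ethers tolerate catalytic sulfonic acid in an aprotic solvent.

Step 10
Reactants: 17 lactone enyne
Product: 18 (3aR,4S,7aR)-4-[(tert-butyldimethylsilyl)oxy]-5-{5-[(4-methoxybenzyl)oxy]pent-1-en-2-yl}-6-methyl-3a,4,7,7a-tetrahydro-1-benzofuran-2(3H)-one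
Conditions: RuCl2(=CHPh)(PCy3)(H2IMes) (second-generation Grubbs catalyst, 10 mol% in two portions), toluene (0.005 M), 80 °C, Ar
Reagents that add atoms: none
Why: Enyne metathesis in which the benzylidene is first converted into the propagating methylidene Ru=CH2, which adds across C5≡C4 to a ruthenacyclobutene that opens to the vinylcarbene Ru=C5–C4(=C15H2); this carbene closes onto the C10=CH2 alkene through a ruthenacyclobutane and releases the C5=C10 bond and a new Ru=CH2, so that the CH2 given up by one methallyl group becomes C15 of the next molecule. The closest known reaction type is the exo ring-closing enyne metathesis of 1,7-enynes bearing an internal alkyne and a 1,1-disubstituted alkene to 1-(alk-1-en-2-yl)cyclohexenes with RuCl2(=CHPh)(PCy3)(H2IMes). The cyclohexene (C5–C6–C7–C8–C9–C10) closes in the exo mode, C5 ending inside and C4 outside the ring, through the four-atom tether C6–C7–C8–C9. No stereocentre is formed, and C6, C7 and C8 are not touched. The step needs six-ring exo closure to win over seven-ring endo closure and over intermolecular metathesis: the cis arrangement of the two arms on the lactone holds alkyne and alkene together, the six-membered ring is the kinetically favoured one, high dilution without added ethylene reserves the vinylcarbene for ring closure, and the silyl ether keeps a free propargylic hydroxyl away from ruthenium and stops the lactone from migrating to the C6 oxygen.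

Step 11
Reactants: 18 diene
Product: 19 (3aR,4S,7aR)-4-[(tert-butyldimethylsilyl)oxy]-5-{(2S)-5-[(4-methoxybenzyl)oxy]pentan-2-yl}-6-methyl-3a,4,7,7a-tetrahydro-1-benzofuran-2(3H)-one
Conditions: RhCl(PPh3)3 (10 mol%), H2 (4 atm), toluene, 40 °C
Reagents that add atoms: none
Why: Homogeneous hydrogenation with Wilkinson's catalyst RhCl(PPh3)3, which reduces the 1,1-disubstituted C4=C15 bond and leaves the tetrasubstituted C5=C10 bond, the diene being twisted so that the pseudoaxial C6 silyloxy group blocks the upper quadrant on the C6 side and the C14 methyl the C10 side, whereby rhodium should enter through the open quadrant beside the equatorial C6–H and place hydrogen on C4 from the C6 side with C15 turned away from the silyloxy group, which corresponds to 4S.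

Step 12
Reactants: 19 saturated lactone
Product: 23 (3aR,4S,7aR)-4-[(tert-butyldimethylsilyl)oxy]-5-{(2S)-5-[(4-methoxybenzyl)oxy]pentan-2-yl}-6-methyl-3-methylidene-3a,4,7,7a-tetrahydro-1-benzofuran-2(3H)-one, via lithium enolate 20 (not isolated), via Mannich base 21 (not isolated), via trimethylammonium iodide 22 (not isolated)
Conditions: LiN(i-Pr)2, THF, −78 °C; CH2=NMe2+ I−, −78 °C → rt; then MeI, MeOH, rt; then aq NaHCO3, CH2Cl2, rt
Reagents that add atoms: dimethylmethylideneammonium iodide (Eschenmoser's salt), C=[N+](C)C.[I-]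
Why: Eschenmoser α-methylenation (enolate Mannich reaction, N-methylation, β-elimination of trimethylamine) at the only enolizable carbonyl, in which the transient C11 centre is lost again and C7, being β to the carbonyl, cannot epimerize.

Step 13
Reactants: 23 silylated α-methylene lactone
Product: 24 (3aS,4S,7aR)-4-hydroxy-5-{(2S)-5-[(4-methoxybenzyl)oxy]pentan-2-yl}-6-methyl-3-methylidene-3a,4,7,7a-tetrahydro-1-benzofuran-2(3H)-one
Conditions: HF·pyridine, pyridine, THF, 0 °C → rt
Reagents that add atoms: none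
Why: Fluoride-mediated desilylation under buffered conditions that spare the PMB ether and the base-sensitive α-methylene lactone, the cis-fused lactone staying in place because a shift to the C6 oxygen would require a trans-fused ring (the 3a descriptor changes only through CIP priorities).

Step 14
Reactants: 24 C6 alcohol; 25 isovaleryl chloride
Product: 26 (3aR,4S,7aR)-5-{(2S)-5-[(4-methoxybenzyl)oxy]pentan-2-yl}-6-methyl-3-methylidene-2-oxo-2,3,3a,4,7,7a-hexahydro-1-benzofuran-4-yl 3-methylbutanoate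
Conditions: pyridine, DMAP (cat.), CH2Cl2, 0 °C → rt
Reagents that add atoms: none
Why: DMAP-catalysed acylation of a secondary allylic alcohol with an acid chloride, which takes place at oxygen and therefore leaves the C6 configuration unchanged.

Step 15
Reactants: 26 PMB-protected ester
Product: 27 (3aR,4S,7aR)-5-[(2S)-5-hydroxypentan-2-yl]-6-methyl-3-methylidene-2-oxo-2,3,3a,4,7,7a-hexahydro-1-benzofuran-4-yl 3-methylbutanoate
Conditions: DDQ, CH2Cl2/pH 7 buffer (10:1), 0 °C
Reagents that add atoms: none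
Why: Oxidative cleavage of a PMB ether with DDQ (hydride abstraction at the electron-rich benzylic position and hydrolysis of the oxocarbenium ion) under neutral conditions that leave the isovalerate, the α-methylene lactone and the ring alkene intact.

Compound list
1 | pent-4-yn-1-ol | C#CCCCO | starting material
2 | 1-methoxy-4-[(pent-4-yn-1-yloxy)methyl]benzene | C#CCCCOCc1ccc(OC)cc1 | intermediate
3 | lithium acetylide of 2 | [Li]C#CCCCOCc1ccc(OC)cc1 | intermediate
4 | 6-[(4-methoxybenzyl)oxy]hex-2-ynal | O=CC#CCCCOCc1ccc(OC)cc1 | intermediate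
5 | mono-tert-butyl succinate (4-tert-butoxy-4-oxobutanoic acid) | OC(=O)CCC(=O)OC(C)(C)C | starting material
6 | (4S)-4-benzyl-1,3-oxazolidin-2-one | O=C1OC[C@H](Cc2ccccc2)N1 | starting material
7 | 4-tert-butoxy-4-oxobutanoic pivalic anhydride | CC(C)(C)OC(=O)CCC(=O)OC(=O)C(C)(C)C | intermediate
8 | tert-butyl 4-[(4S)-4-benzyl-2-oxo-1,3-oxazolidin-3-yl]-4-oxobutanoate | O=C1OC[C@H](Cc2ccccc2)N1C(=O)CCC(=O)OC(C)(C)C | intermediate
9 | (Z)-dibutylboron enolate of 8 | CCCCB(CCCC)O/C(=C\CC(=O)OC(C)(C)C)N1C(=O)OC[C@@H]1Cc1ccccc1 | intermediate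
10 | tert-butyl (3S,4S)-3-{[(4S)-4-benzyl-2-oxo-1,3-oxazolidin-3-yl]carbonyl}-4-hydroxy-9-[(4-methoxybenzyl)oxy]non-5-ynoate | O=C1OC[C@H](Cc2ccccc2)N1C(=O)[C@@H](CC(=O)OC(C)(C)C)[C@H](O)C#CCCCOCc1ccc(OC)cc1 | intermediate
11 | tert-butyl (3S,4S)-3-{[(4S)-4-benzyl-2-oxo-1,3-oxazolidin-3-yl]carbonyl}-4-[(tert-butyldimethylsilyl)oxy]-9-[(4-methoxybenzyl)oxy]non-5-ynoate | O=C1OC[C@H](Cc2ccccc2)N1C(=O)[C@@H](CC(=O)OC(C)(C)C)[C@H](O[Si](C)(C)C(C)(C)C)C#CCCCOCc1ccc(OC)cc1 | intermediate
12 | tert-butyl (3R,4S)-4-[(tert-butyldimethylsilyl)oxy]-3-(hydroxymethyl)-9-[(4-methoxybenzyl)oxy]non-5-ynoate | OC[C@@H](CC(=O)OC(C)(C)C)[C@H](O[Si](C)(C)C(C)(C)C)C#CCCCOCc1ccc(OC)cc1 | intermediate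
13 | tert-butyl (3S,4S)-4-[(tert-butyldimethylsilyl)oxy]-3-formyl-9-[(4-methoxybenzyl)oxy]non-5-ynoate | O=C[C@@H](CC(=O)OC(C)(C)C)[C@H](O[Si](C)(C)C(C)(C)C)C#CCCCOCc1ccc(OC)cc1 | intermediate
14 | 2-methylallylmagnesium chloride | C=C(C)C[Mg]Cl | starting material
15 | B-(2-methylallyl)diisopinocampheylborane, both isopinocampheyl groups from (−)-α-pinene | C=C(C)CB([C@H]1C[C@H]2C[C@@H]([C@@H]1C)C2(C)C)[C@H]1C[C@H]2C[C@@H]([C@@H]1C)C2(C)C | intermediate
16 | tert-butyl (3R,4S)-4-[(tert-butyldimethylsilyl)oxy]-3-[(1R)-1-hydroxy-3-methylbut-3-en-1-yl]-9-[(4-methoxybenzyl)oxy]non-5-ynoate | C=C(C)C[C@@H](O)[C@@H](CC(=O)OC(C)(C)C)[C@H](O[Si](C)(C)C(C)(C)C)C#CCCCOCc1ccc(OC)cc1 | intermediate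
17 | (4R,5R)-4-{(1S)-1-[(tert-butyldimethylsilyl)oxy]-6-[(4-methoxybenzyl)oxy]hex-2-yn-1-yl}-5-(2-methylprop-2-en-1-yl)oxolan-2-one | C1C(=O)O[C@H](CC(C)=C)[C@@H]1[C@H](O[Si](C)(C)C(C)(C)C)C#CCCCOCc1ccc(OC)cc1 | intermediate
18 | (3aR,4S,7aR)-4-[(tert-butyldimethylsilyl)oxy]-5-{5-[(4-methoxybenzyl)oxy]pent-1-en-2-yl}-6-methyl-3a,4,7,7a-tetrahydro-1-benzofuran-2(3H)-one | C1C(=O)O[C@@H]2CC(C)=C(C(=C)CCCOCc3ccc(OC)cc3)[C@@H](O[Si](C)(C)C(C)(C)C)[C@H]12 | intermediate
19 | (3aR,4S,7aR)-4-[(tert-butyldimethylsilyl)oxy]-5-{(2S)-5-[(4-methoxybenzyl)oxy]pentan-2-yl}-6-methyl-3a,4,7,7a-tetrahydro-1-benzofuran-2(3H)-one | C1C(=O)O[C@@H]2CC(C)=C([C@@H](C)CCCOCc3ccc(OC)cc3)[C@@H](O[Si](C)(C)C(C)(C)C)[C@H]12 | intermediate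
20 | lithium enolate of lactone 19 | C1=C(O[Li])O[C@@H]2CC(C)=C([C@@H](C)CCCOCc3ccc(OC)cc3)[C@@H](O[Si](C)(C)C(C)(C)C)[C@H]12 | intermediate
21 | 3-[(dimethylamino)methyl] derivative of 19 (C11 epimers) | CN(C)CC1C(=O)O[C@@H]2CC(C)=C([C@@H](C)CCCOCc3ccc(OC)cc3)[C@@H](O[Si](C)(C)C(C)(C)C)[C@H]12 | intermediate
22 | 3-[(trimethylammonio)methyl] derivative of 19, iodide (C11 epimers) | C[N+](C)(C)CC1C(=O)O[C@@H]2CC(C)=C([C@@H](C)CCCOCc3ccc(OC)cc3)[C@@H](O[Si](C)(C)C(C)(C)C)[C@H]12.[I-] | intermediate
23 | (3aR,4S,7aR)-4-[(tert-butyldimethylsilyl)oxy]-5-{(2S)-5-[(4-methoxybenzyl)oxy]pentan-2-yl}-6-methyl-3-methylidene-3a,4,7,7a-tetrahydro-1-benzofuran-2(3H)-one | C=C1C(=O)O[C@@H]2CC(C)=C([C@@H](C)CCCOCc3ccc(OC)cc3)[C@@H](O[Si](C)(C)C(C)(C)C)[C@H]12 | intermediate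
24 | (3aS,4S,7aR)-4-hydroxy-5-{(2S)-5-[(4-methoxybenzyl)oxy]pentan-2-yl}-6-methyl-3-methylidene-3a,4,7,7a-tetrahydro-1-benzofuran-2(3H)-one | C=C1C(=O)O[C@@H]2CC(C)=C([C@@H](C)CCCOCc3ccc(OC)cc3)[C@@H](O)[C@H]12 | intermediate
25 | isovaleryl chloride (3-methylbutanoyl chloride) | CC(C)CC(Cl)=O | starting material
26 | (3aR,4S,7aR)-5-{(2S)-5-[(4-methoxybenzyl)oxy]pentan-2-yl}-6-methyl-3-methylidene-2-oxo-2,3,3a,4,7,7a-hexahydro-1-benzofuran-4-yl 3-methylbutanoate | C=C1C(=O)O[C@@H]2CC(C)=C([C@@H](C)CCCOCc3ccc(OC)cc3)[C@@H](OC(=O)CC(C)C)[C@H]12 | intermediate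
27 | (3aR,4S,7aR)-5-[(2S)-5-hydroxypentan-2-yl]-6-methyl-3-methylidene-2-oxo-2,3,3a,4,7,7a-hexahydro-1-benzofuran-4-yl 3-methylbutanoate | C=C1C(=O)O[C@@H]2CC(C)=C([C@@H](C)CCCO)[C@@H](OC(=O)CC(C)C)[C@H]12 | target

Total step count: 15. Longest linear sequence: 14 steps (1 → 27 through steps 1, 2 and 4–15).

Steps most likely to fail

Step 10. The vinylcarbene may be too slow to capture the 1,1-disubstituted alkene, because this forms a tetrasubstituted C5=C10 bond, so that oligomerization or catalyst decay takes over; closure to the seven-membered ring is the other danger. The fallback is a two-stage closure that sets out from 17 and returns at 18. Cross enyne metathesis of 17 with ethylene (RuCl2(=CHPh)(PCy3)(H2IMes), ethylene 1 atm, toluene, 80 °C) should give the acyclic diene (4R,5R)-4-{(1S)-1-[(tert-butyldimethylsilyl)oxy]-6-[(4-methoxybenzyl)oxy]-2,3-dimethylidenehexyl}-5-(2-methylprop-2-en-1-yl)oxolan-2-one F1. Its C5=CH2 and C10=CH2 termini are then joined by ring-closing diene metathesis with a catalyst made for tetrasubstituted alkenes, RuCl2(=CH-C6H4-2-O-i-Pr)(NHC) with NHC = 1,3-bis(2-methylphenyl)imidazolidin-2-ylidene, in toluene at 80 °C under an argon sweep, to give 18.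

Step 11. Facial discrimination at C4 may be poor, because the reacting alkene sits on the freely rotating C5–C4 bond and both rotamers can be reduced through more than one quadrant. The fallback moves stereocontrol from the substrate to the catalyst; it sets out from 18 and returns at 19. It is an asymmetric hydrogenation of the 1,1-disubstituted alkene with a chiral iridium phosphinooxazoline complex, [Ir(cod)(L)][B(3,5-(CF3)2C6H3)4] with L = 4-tert-butyl-2-[2-(diphenylphosphino)phenyl]-4,5-dihydrooxazole (H2 1–5 atm, CH2Cl2, rt). The ligand antipode used is the one found to be matched with the C6–C8 centres in a trial with each; no new compound arises (F0).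

Step 8. Reagent control may be incomplete against the Felkin preference of the α-branched aldehyde, so that the C8 epimer accompanies 16. The fallback corrects the centre by inversion; it sets out from 13 (addition as in step 8) and returns at 16. The epimer tert-butyl (3R,4S)-4-[(tert-butyldimethylsilyl)oxy]-3-[(1S)-1-hydroxy-3-methylbut-3-en-1-yl]-9-[(4-methoxybenzyl)oxy]non-5-ynoate F2 is separated and subjected to Mitsunobu inversion (4-nitrobenzoic acid, PPh3, DIAD, toluene, 0 °C → rt). This should give tert-butyl (3R,4S)-4-[(tert-butyldimethylsilyl)oxy]-9-[(4-methoxybenzyl)oxy]-3-{(1R)-3-methyl-1-[(4-nitrobenzoyl)oxy]but-3-en-1-yl}non-5-ynoate F3, and methanolysis (K2CO3, MeOH, 0 °C) then gives 16.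

Further compounds
F1 | step 10 | (4R,5R)-4-{(1S)-1-[(tert-butyldimethylsilyl)oxy]-6-[(4-methoxybenzyl)oxy]-2,3-dimethylidenehexyl}-5-(2-methylprop-2-en-1-yl)oxolan-2-one | C1C(=O)O[C@H](CC(C)=C)[C@@H]1[C@H](O[Si](C)(C)C(C)(C)C)C(=C)C(=C)CCCOCc1ccc(OC)cc1
F0 | step 11 | none | none
F2 | step 8 | tert-butyl (3R,4S)-4-[(tert-butyldimethylsilyl)oxy]-3-[(1S)-1-hydroxy-3-methylbut-3-en-1-yl]-9-[(4-methoxybenzyl)oxy]non-5-ynoate | C=C(C)C[C@H](O)[C@@H](CC(=O)OC(C)(C)C)[C@H](O[Si](C)(C)C(C)(C)C)C#CCCCOCc1ccc(OC)cc1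
F3 | step 8 | tert-butyl (3R,4S)-4-[(tert-butyldimethylsilyl)oxy]-9-[(4-methoxybenzyl)oxy]-3-{(1R)-3-methyl-1-[(4-nitrobenzoyl)oxy]but-3-en-1-yl}non-5-ynoate | C=C(C)C[C@@H](OC(=O)c1ccc(cc1)[N+](=O)[O-])[C@@H](CC(=O)OC(C)(C)C)[C@H](O[Si](C)(C)C(C)(C)C)C#CCCCOCc1ccc(OC)cc1
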